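**Retrosynthetic overview**
- Bleochrin B comes from its penta-O-benzyl ether 26 by hydrogenolysis. The strategy rests on ring A, a hexasubstituted benzene in which C1 (OMe) and C3 (OH) are meta, C2 between them carries a 4-oxybenzyl group, and C4, C5, C6 carry benzyl, arylethyl and benzyl groups. This is the 1-hydroxy-2-alkyl-3-alkoxy-4,5,6-trialkyl pattern of a cyclobutenone/1-alkoxyalkyne benzannulation.
- Ring A is cut at C2–C3, C1–C6 and C3–C4 into cyclobutenone 21 (which gives C3, C4, C5, C6) and methoxyalkyne 4 (which gives C1, C2 and the OMe).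
- 21 comes from 3-methoxycyclobutenone 8 by addition of arylethyllithium 19 and acid transposition; 8 comes from a ketene/ynol ether [2+2] that uses the same alkyne 4.
- Ring B is bought as 2-bromo-4-hydroxybenzaldehyde and elaborated to diarylmethane 14 and iodide 18. The four-membered ring is made first (step 3) and ring A last (step 10).

Key step: step 10

Remark: the target is achiral. The sp3 stereocentres that appear on the way (C4 of the cyclobutenones, the carbinol carbons of 13 and 20) are formed without control and are all erased later. Compound 26 carries five aryl benzyl ethers, one for each phenol other than the ring A C3 OH.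

**Step 1**
Reactants: 1 chloroacetaldehyde dimethyl acetal, 2 4-benzyloxybenzyl bromide
Product: 4 1-methoxy-3-(4-benzyloxyphenyl)prop-1-yne, via lithium methoxyacetylide 3 (not isolated)
Conditions: LiNEt2 (3.0 equiv, from Et2NH and n-BuLi), THF, 0 °C; then 2, DMPU, −78 to 0 °C; chromatography on Et3N-deactivated silica
Reagents that add atoms: none
Why: Three equivalents of amide base remove methanol and HCl from the acetal by double elimination and metalate the resulting methoxyacetylene, and the lithium acetylide is then C-alkylated in an SN2 reaction by the reactive benzylic bromide at low temperature, where the liberated diethylamine is the slower nucleophile.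

**Step 2**
Reactants: 5 3-(4-benzyloxyphenyl)propanoic acid
Product: 6 3-(4-benzyloxyphenyl)propanoyl chloride
Conditions: (COCl)2, cat. DMF, CH2Cl2, 0 °C to rt
Reagents that add atoms: oxalyl chloride, ClC(=O)C(Cl)=O
Why: Standard acid chloride formation through the catalytic chloroiminium species, which leaves the aryl benzyl ether untouched.

**Step 3**
Reactants: 6 3-(4-benzyloxyphenyl)propanoyl chloride, 4 1-methoxy-3-(4-benzyloxyphenyl)prop-1-yne
Product: 8 3-methoxy-2,4-bis(4-benzyloxybenzyl)cyclobut-2-en-1-one (racemic at C4), via ketene 7 (not isolated)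
Conditions: Et3N, CH2Cl2, slow addition of 6 to 4, 0 °C to rt
Reagents that add atoms: none
Why: Triethylamine dehydrochlorinates 6 to the aldoketene 7, which undergoes a ketene–ynol ether [2+2] cycloaddition in which the nucleophilic benzyl-bearing alkyne carbon bonds to the ketene carbonyl carbon, so OMe ends at C3; slow addition keeps 7 dilute against dimerization, and C4 forms racemic, which is of no consequence.

**Step 4**
Reactants: 9 2-bromo-4-hydroxybenzaldehyde
Product: 10 4-benzyloxy-2-bromobenzaldehyde
Conditions: BnBr, K2CO3, DMF, rt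
Reagents that add atoms: benzyl bromide, BrCc1ccccc1
Why: Williamson etherification of the acidic para-formyl phenol, which is O-alkylated cleanly under carbonate conditions.

**Step 5**
Reactants: 10 4-benzyloxy-2-bromobenzaldehyde, 11 1-benzyloxy-4-bromobenzene
Product: 13 (4-benzyloxy-2-bromophenyl)(4-benzyloxyphenyl)methanol (racemic), via Grignard reagent 12 (not isolated)
Conditions: Mg, THF, rt (11 to 12); then 10, THF, 0 °C; aq NH4Cl
Reagents that add atoms: none
Why: Grignard addition of the aryl nucleophile to the aldehyde, which does not disturb the ring bromide at 0 °C; the carbinol stereocentre forms racemic and is removed in step 6.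

**Step 6**
Reactants: 13 (4-benzyloxy-2-bromophenyl)(4-benzyloxyphenyl)methanol
Product: 14 4-benzyloxy-2-bromo-1-(4-benzyloxybenzyl)benzene
Conditions: Et3SiH, CF3CO2H, CH2Cl2, 0 °C
Reagents that add atoms: none
Why: Ionic hydrogenation, in which the diarylmethyl cation stabilized by two para-alkoxy groups forms under mild acid and is trapped by silane hydride, under which the benzyl ethers and the aryl bromide persist.

**Step 7**
Reactants: 14 4-benzyloxy-2-bromo-1-(4-benzyloxybenzyl)benzene, 15 ethylene oxide
Product: 17 2-[5-benzyloxy-2-(4-benzyloxybenzyl)phenyl]ethanol, via aryllithium 16 (not isolated)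
Conditions: n-BuLi, THF, −78 °C; then 15 (excess), −78 to 0 °C; aq NH4Cl
Reagents that add atoms: none
Why: Bromine–lithium exchange is faster at −78 °C than deprotonation of the diarylmethane or benzyl ether CH2 groups, and the aryllithium opens the epoxide by SN2 attack to add the two-carbon arm.

**Step 8**
Reactants: 17 2-[5-benzyloxy-2-(4-benzyloxybenzyl)phenyl]ethanol
Product: 18 2-[5-benzyloxy-2-(4-benzyloxybenzyl)phenyl]ethyl iodide
Conditions: I2, PPh3, imidazole, CH2Cl2, 0 °C to rt
Reagents that add atoms: iodine, II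
Why: Appel iodination of an unhindered primary alcohol through the alkoxyphosphonium iodide under neutral buffered conditions.

**Step 9**
Reactants: 18 2-[5-benzyloxy-2-(4-benzyloxybenzyl)phenyl]ethyl iodide, 8 3-methoxy-2,4-bis(4-benzyloxybenzyl)cyclobut-2-en-1-one
Product: 21 2,4-bis(4-benzyloxybenzyl)-3-{2-[5-benzyloxy-2-(4-benzyloxybenzyl)phenyl]ethyl}cyclobut-2-en-1-one (racemic at C4), via alkyllithium 19 (not isolated), via cyclobutenol 20 (not isolated)
Conditions: t-BuLi (2.0 equiv), Et2O/pentane, −78 °C; then 8, THF, −78 °C; then 1 M HCl, THF, 0 °C to rt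
Reagents that add atoms: water, O
Why: Iodine–lithium exchange gives the primary alkyllithium, which adds 1,2 to the vinylogous ester carbonyl (C4 enolization would create a cyclobutadienolate and is disfavoured), and aqueous acid then hydrolyses the enol ether and expels the tertiary hydroxyl in a Stork–Danheiser transposition; the carbinol carbon of 20 forms as a diastereomer mixture and becomes sp2, while C4 stays racemic.

**Step 10**
Reactants: 21 2,4-bis(4-benzyloxybenzyl)-3-{2-[5-benzyloxy-2-(4-benzyloxybenzyl)phenyl]ethyl}cyclobut-2-en-1-one, 4 1-methoxy-3-(4-benzyloxyphenyl)prop-1-yne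
Product: 26 penta-O-benzyl bleochrin B, via vinylketene 22 (not isolated), via vinylcyclobutenone 23 (not isolated), via dienylketene 24 (not isolated), via cyclohexadienone 25 (not isolated)
Conditions: 4 (1.5 equiv), PhMe, 80 °C then 110 °C, sealed tube
Reagents that add atoms: none
Why: Heating opens 21 by 4π electrocyclic cleavage of the C1–C4 bond to vinylketene 22, whose ketene C=C adds the ynol ether 4 in a [2+2] cycloaddition to give 4-vinylcyclobutenone 23; a second 4π opening gives dienylketene 24, which closes ring A by thermal 6π electrocyclization (bond between the former carbonyl carbon C1 and the former C4) to dienone 25, and tautomerization of 25 delivers the phenol. This is the Danheiser benzannulation of a cyclobutenone with a 1-alkoxyalkyne, used here at the hexasubstituted end of its scope. Three ring C–C bonds are made (alkyne carbon to former C1, alkyne carbon to former C2, and C1 to C4), so the ring carries OH, benzyl, OMe, benzyl, arylethyl, benzyl in the required order. No stereocentre survives, since the racemic C4 of 21, the quaternary carbon of 23 and the sp3 carbon of 25 all end sp2. The selectivity needed is the regiochemistry of the ketene–alkyne [2+2], which the oxygen-polarized triple bond secures: its nucleophilic benzyl-bearing carbon attacks the electrophilic ketene carbonyl carbon, so the methoxy carbon bonds to the former C2. The methoxy group cannot undergo the retro-ene loss of alkene that consumes ethoxyalkynes on heating, and the two ortho benzyl groups shield the new OH from acylation by ketene 22.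

**Step 11**
Reactants: 26 penta-O-benzyl bleochrin B
Product: 27 bleochrin B
Conditions: H2 (1 atm), Pd/C, EtOAc/MeOH, rt
Reagents that add atoms: none
Why: Catalytic hydrogenolysis cleaves the five aryl benzyl ethers, while the diarylmethane and bibenzyl C–C bonds, the aryl methyl ether and the free phenol are inert under these conditions.

**Compound list**
1 | chloroacetaldehyde dimethyl acetal | COC(CCl)OC | starting material
2 | 4-benzyloxybenzyl bromide | BrCc1ccc(OCc2ccccc2)cc1 | starting material
3 | lithium methoxyacetylide | [Li]C#COC | intermediate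
4 | 1-methoxy-3-(4-benzyloxyphenyl)prop-1-yne | COC#CCc1ccc(OCc2ccccc2)cc1 | intermediate
5 | 3-(4-benzyloxyphenyl)propanoic acid | OC(=O)CCc1ccc(OCc2ccccc2)cc1 | starting material
6 | 3-(4-benzyloxyphenyl)propanoyl chloride | ClC(=O)CCc1ccc(OCc2ccccc2)cc1 | intermediate
7 | (4-benzyloxybenzyl)ketene | O=C=CCc1ccc(OCc2ccccc2)cc1 | intermediate
8 | 3-methoxy-2,4-bis(4-benzyloxybenzyl)cyclobut-2-en-1-one (racemic at C4) | COC1=C(Cc2ccc(OCc3ccccc3)cc2)C(=O)C1Cc1ccc(OCc2ccccc2)cc1 | intermediate
9 | 2-bromo-4-hydroxybenzaldehyde | O=Cc1ccc(O)cc1Br | starting material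
10 | 4-benzyloxy-2-bromobenzaldehyde | O=Cc1ccc(OCc2ccccc2)cc1Br | intermediate
11 | 1-benzyloxy-4-bromobenzene | Brc1ccc(OCc2ccccc2)cc1 | starting material
12 | 4-benzyloxyphenylmagnesium bromide | Br[Mg]c1ccc(OCc2ccccc2)cc1 | intermediate
13 | (4-benzyloxy-2-bromophenyl)(4-benzyloxyphenyl)methanol (racemic) | OC(c1ccc(OCc2ccccc2)cc1Br)c1ccc(OCc2ccccc2)cc1 | intermediate
14 | 4-benzyloxy-2-bromo-1-(4-benzyloxybenzyl)benzene | Brc1cc(OCc2ccccc2)ccc1Cc1ccc(OCc2ccccc2)cc1 | intermediate
15 | ethylene oxide | C1CO1 | starting material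
16 | 5-benzyloxy-2-(4-benzyloxybenzyl)phenyllithium | [Li]c1cc(OCc2ccccc2)ccc1Cc1ccc(OCc2ccccc2)cc1 | intermediate
17 | 2-[5-benzyloxy-2-(4-benzyloxybenzyl)phenyl]ethanol | OCCc1cc(OCc2ccccc2)ccc1Cc1ccc(OCc2ccccc2)cc1 | intermediate
18 | 2-[5-benzyloxy-2-(4-benzyloxybenzyl)phenyl]ethyl iodide | ICCc1cc(OCc2ccccc2)ccc1Cc1ccc(OCc2ccccc2)cc1 | intermediate
19 | 2-[5-benzyloxy-2-(4-benzyloxybenzyl)phenyl]ethyllithium | [Li]CCc1cc(OCc2ccccc2)ccc1Cc1ccc(OCc2ccccc2)cc1 | intermediate
20 | 1-{2-[5-benzyloxy-2-(4-benzyloxybenzyl)phenyl]ethyl}-3-methoxy-2,4-bis(4-benzyloxybenzyl)cyclobut-2-en-1-ol (racemic diastereomer mixture) | COC1=C(Cc2ccc(OCc3ccccc3)cc2)C(O)(CCc2cc(OCc3ccccc3)ccc2Cc2ccc(OCc3ccccc3)cc2)C1Cc1ccc(OCc2ccccc2)cc1 | intermediate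
21 | 2,4-bis(4-benzyloxybenzyl)-3-{2-[5-benzyloxy-2-(4-benzyloxybenzyl)phenyl]ethyl}cyclobut-2-en-1-one (racemic at C4) | O=C1C(Cc2ccc(OCc3ccccc3)cc2)C(CCc2cc(OCc3ccccc3)ccc2Cc2ccc(OCc3ccccc3)cc2)=C1Cc1ccc(OCc2ccccc2)cc1 | intermediate
22 | vinylketene from ring opening of 21 (benzyl group at the terminus trans to the ketene-bearing carbon) | O=C=C(Cc1ccc(OCc2ccccc2)cc1)/C(CCc1cc(OCc2ccccc2)ccc1Cc1ccc(OCc2ccccc2)cc1)=C/Cc1ccc(OCc2ccccc2)cc1 | intermediate
23 | 2,4-bis(4-benzyloxybenzyl)-3-methoxy-4-(1,3-disubstituted propenyl)cyclobut-2-en-1-one, the [2+2] adduct (racemic at C4) | O=C1C(Cc2ccc(OCc3ccccc3)cc2)=C(OC)C1(Cc1ccc(OCc2ccccc2)cc1)/C(CCc1cc(OCc2ccccc2)ccc1Cc1ccc(OCc2ccccc2)cc1)=C/Cc1ccc(OCc2ccccc2)cc1 | intermediate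
24 | dienylketene from ring opening of 23 (ketene-bearing carbon and vinyl group cis on the central double bond) | O=C=C(Cc1ccc(OCc2ccccc2)cc1)/C(OC)=C(Cc1ccc(OCc2ccccc2)cc1)\C(CCc1cc(OCc2ccccc2)ccc1Cc1ccc(OCc2ccccc2)cc1)=C\Cc1ccc(OCc2ccccc2)cc1 | intermediate
25 | 2,4,6-tris(4-benzyloxybenzyl)-3-methoxy-5-(arylethyl)cyclohexa-2,4-dien-1-one (racemic at C6) | O=C1C(Cc2ccc(OCc3ccccc3)cc2)=C(OC)C(Cc2ccc(OCc3ccccc3)cc2)=C(CCc2cc(OCc3ccccc3)ccc2Cc2ccc(OCc3ccccc3)cc2)C1Cc1ccc(OCc2ccccc2)cc1 | intermediate
26 | penta-O-benzyl bleochrin B | COc1c(Cc2ccc(OCc3ccccc3)cc2)c(O)c(Cc2ccc(OCc3ccccc3)cc2)c(CCc2cc(OCc3ccccc3)ccc2Cc2ccc(OCc3ccccc3)cc2)c1Cc1ccc(OCc2ccccc2)cc1 | intermediate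
27 | bleochrin B | COc1c(Cc2ccc(O)cc2)c(O)c(Cc2ccc(O)cc2)c(CCc2cc(O)ccc2Cc2ccc(O)cc2)c1Cc1ccc(O)cc1 | target

**Step count**
Total: 11 steps. Longest linear sequence: 8 steps (steps 4 to 11, from 9).

**Steps most likely to fail**

1. Step 10. The fully substituted vinylketene 22 may add to 4 more slowly than it dimerizes or acylates the new phenol, and the crowded dienylketene may close slowly, so that thermal loss of 4 outruns annulation. Acylation alone would be met by a brief K2CO3/MeOH methanolysis on work-up. The fallback relieves the congestion and sets out from ynol ether 4 and iodide 18. Ketene gas (from acetone pyrolysis) is added to 4 in CH2Cl2 at 0 °C to give 3-methoxy-2-(4-benzyloxybenzyl)cyclobut-2-en-1-one F1. Addition of alkyllithium 19 (from 18, as in step 9) and acid transposition should give the 4-unsubstituted 2-(4-benzyloxybenzyl)-3-{2-[5-benzyloxy-2-(4-benzyloxybenzyl)phenyl]ethyl}cyclobut-2-en-1-one F2. This is benzannulated with 4 under the conditions of step 10, the well-precedented case, to give 2,4-bis(4-benzyloxybenzyl)-5-{2-[5-benzyloxy-2-(4-benzyloxybenzyl)phenyl]ethyl}-3-methoxyphenol F3, whose only open ring position is C6. Ortho-C-benzylation of its sodium phenoxide (NaH, PhMe, reflux) with bromide 2 then brings the route back at 26.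

2. Step 1. The liberated diethylamine may be N-benzylated in competition with the acetylide, and the product may isomerize by base to the allenyl ether or hydrate on acidic supports. The fallback separates metalation from C–C bond formation and sets out from 1 and 2. Acetylide 3, generated as in step 1, is quenched with Bu3SnCl to give tributyl(methoxyethynyl)stannane F4. Stille coupling of F4 with bromide 2 (Pd(PPh3)4, THF, 50 °C), under neutral and base-free conditions, comes back to the route at 4.

3. Step 3. Amine-promoted generation of the aldoketene 7 all at once may lead to dimerization that outpaces the cycloaddition. The fallback generates the same ketene slowly and without amine, and sets out from bromide 2. Commercial ethoxyacetylene is lithiated (n-BuLi, THF, −78 °C) to lithium ethoxyacetylide F5 and alkylated with 2 (DMPU) to 1-ethoxy-3-(4-benzyloxyphenyl)prop-1-yne F6. On heating at about 110 to 120 °C in xylene, F6 loses ethylene by retro-ene fragmentation to ketene 7, which is trapped by remaining F6 to give 3-ethoxy-2,4-bis(4-benzyloxybenzyl)cyclobut-2-en-1-one F7. F7 takes the place of 8 in step 9, with ethanol lost instead of methanol, and the route is rejoined at 21.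

**Further compounds**
F1 | step 10 | 3-methoxy-2-(4-benzyloxybenzyl)cyclobut-2-en-1-one | COC1=C(Cc2ccc(OCc3ccccc3)cc2)C(=O)C1
F2 | step 10 | 2-(4-benzyloxybenzyl)-3-{2-[5-benzyloxy-2-(4-benzyloxybenzyl)phenyl]ethyl}cyclobut-2-en-1-one | O=C1CC(CCc2cc(OCc3ccccc3)ccc2Cc2ccc(OCc3ccccc3)cc2)=C1Cc1ccc(OCc2ccccc2)cc1
F3 | step 10 | 2,4-bis(4-benzyloxybenzyl)-5-{2-[5-benzyloxy-2-(4-benzyloxybenzyl)phenyl]ethyl}-3-methoxyphenol | COc1c(Cc2ccc(OCc3ccccc3)cc2)c(O)cc(CCc2cc(OCc3ccccc3)ccc2Cc2ccc(OCc3ccccc3)cc2)c1Cc1ccc(OCc2ccccc2)cc1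
F4 | step 1 | tributyl(methoxyethynyl)stannane | CCCC[Sn](CCCC)(CCCC)C#COC
F5 | step 3 | lithium ethoxyacetylide | [Li]C#COCC
F6 | step 3 | 1-ethoxy-3-(4-benzyloxyphenyl)prop-1-yne | CCOC#CCc1ccc(OCc2ccccc2)cc1
F7 | step 3 | 3-ethoxy-2,4-bis(4-benzyloxybenzyl)cyclobut-2-en-1-one (racemic at C4) | CCOC1=C(Cc2ccc(OCc3ccccc3)cc2)C(=O)C1Cc1ccc(OCc2ccccc2)cc1
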